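Amounts first: in this flask the charged substrate stands as substrate, as target, or in unseen forms, so the gap between the charge and the two readings counts what has left sight.

- south-east: substrate 0.20 M; reagent 0.16 M; the very flask that is asked about, followed so far
- flask: substrate 0.20 M; reagent 0.160 M; time 8.0 d

- south-east (time / h: target / %, substrate / %): 2.50: 9.9, 63.2; 5.00: 24.4, 55.5; 8.00: 33.9, 48.1; 10.0: 35.4, 44.4; 12.0: 36.8, 41.1; 15.0: 36.4, 38.3

(standard deviation of a reading: 0.5 percentage points)

- time, not beyond 8.0 d, at which the flask holds most target
- the amount of target, in percent of the substrate charged, at that time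
- earliest time at which at least nineteen twentieths of that best amount are there, in d
- latest time at which they still are, in d

- the analysis behind the earlier runs scatters by 0.5 percentage points, standard deviation

Late in the run target barely rose while the gap kept growing, so I wanted the rate at which target itself is lost. I needed the gain of the gap, the target present meanwhile, and the span. The span was exact. Target could be replaced by its mean, 35.6%, and the mean of the two end readings, 35.1%, shows how little that choice matters. The gain mattered: from 8.00 h to 15.0 h it was 7.3 percentage points, and the readings behind it put an uncertainty near 1 point on it, about 13.7% of the result.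

Dividing gave 0.703 d⁻¹. This first-order constant, gap gained per day per unit of target, I called the leak. If unseen forms were still draining, the gap understated the loss, so I took it as likely low. With no feed, target at that leak falls to half in 0.987 d; counted from the highest reading, at 12.0 h, that gave 1.49 d, and I expected the window to shut before then.

The forecast gave, in the order asked, 0.6 d, 37.2%, 0.39 d and 2 d, the last later than my limit, adding: “The decline afterwards is the real unknown”.

The flask gave, in the same order, 0.550 d, 37.0%, 0.392 d and 0.762 d, so it shut earlier than forecast.

    reagent ⇌ dormant form (K = 2.30, k = 2.30 × 10⁻⁴ s⁻¹)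
    intermediate B → target (k = 3.70 × 10⁻⁴ s⁻¹)
    intermediate A → intermediate C (k = 2.00 × 10⁻⁴ s⁻¹)
    substrate + reagent ⇌ intermediate A (K = 5.60 M⁻¹, k = 0.00330 M⁻¹ s⁻¹)
    reagent + intermediate B ⇌ intermediate D (K = 5.90 M⁻¹, k = 7.60 × 10⁻⁵ M⁻¹ s⁻¹)
    target → over-reaction product (k = 1.40 × 10⁻⁵ s⁻¹)
    intermediate D ⇌ intermediate E (K = 5.90, k = 2.90 × 10⁻⁴ s⁻¹)
    substrate + reagent → intermediate B (k = 8.40 × 10⁻⁵ M⁻¹ s⁻¹)
    intermediate B ⇌ intermediate C (K = 0.600, k = 1.30 × 10⁻⁴ s⁻¹)

The loss is the step from target to over-reaction product: the simulated run without that step peaks at 79.8% instead of 37.0%. From 0.550 d to 0.800 d the leak predicts 6.3 points of that product, and the flask made 11 points, so the leak had read low. In the neighbour with 0.50 M of substrate, 32.0% of over-reaction product at 8.00 d divided by the leak and that time gives a mean target of 5.69%, against a best of 19.9%.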